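**Retrosynthetic overview**
- The target is the (S)-dihydrodaidzein skeleton (A ring fused to the chroman-4-one C ring, 4-hydroxyphenyl B ring on C3) with one prenyl group on A-ring C6 beside the C7–OH and one on B-ring C3' beside the C4'–OH. This pair of ortho-prenylphenol units on an otherwise unprotected core is the feature the plan rests on.
- Last disconnection: the two aryl–CH2 bonds (C6–prenyl and C3'–prenyl), made by two regiocomplementary aromatic prenyltransferases from (S)-dihydrodaidzein and two dimethylallyl diphosphate units.
- (S)-Dihydrodaidzein comes from daidzein by O-benzylation, Ru-catalysed transfer hydrogenation with dynamic kinetic resolution (sets C3), reoxidation at C4 and hydrogenolysis. The diphosphate comes from prenyl bromide.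
- No ring is formed in the route: rings A, B and C are all bought with daidzein, and only C2=C3 of ring C is saturated.

Key step: step 6

Assumption: the two prenyltransferases are recombinant His-tagged proteins from E. coli, used as catalysts after an analytical-scale check of a small enzyme panel for C6 and C3' selectivity on 6; diphosphates are drawn as free acids but handled as ammonium salts.

**Step 1**
Reactants: 1 daidzein
Product: 2 7-benzyloxy-3-(4-benzyloxyphenyl)-4H-chromen-4-one (7,4'-di-O-benzyldaidzein)
Conditions: BnBr (2.5 equiv), K2CO3 (3 equiv), DMF, 60 °C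
Reagents that add atoms: benzyl bromide, BrCc1ccccc1
Why: Williamson etherification of the two phenoxides should be clean, because daidzein has no chelated 5-OH and no other nucleophilic site.

**Step 2**
Reactants: 2 7,4'-di-O-benzyldaidzein
Product: 4 (3S,4S)-7-benzyloxy-3-(4-benzyloxyphenyl)chroman-4-ol, via racemic 7,4'-dibenzyloxyisoflavanone 3 (not isolated)
Conditions: RuCl[(S,S)-TsDPEN](p-cymene) (cat.), HCO2H/Et3N (5:2), DMF, 40 °C
Reagents that add atoms: none
Why: Noyori–Ikariya asymmetric transfer hydrogenation run as a domino sequence, in which Ru–H conjugate reduction of the chromone C2=C3 gives the configurationally labile isoflavanone 3, its enantiomers equilibrate through the enol in the amine/formate medium, and the (S,S)-catalyst reduces the C4 ketone of the (3S)-enantiomer faster (dynamic kinetic resolution), delivering hydride to the face that gives the (4S)-benzylic alcohol (aryl ketone model) cis to the C3 aryl group, so that C3 (S) and C4 (S) are both set by the catalyst.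

**Step 3**
Reactants: 4 (3S,4S)-cis-isoflavan-4-ol dibenzyl ether
Product: 5 (S)-7-benzyloxy-3-(4-benzyloxyphenyl)chroman-4-one
Conditions: Dess–Martin periodinane (1.3 equiv), NaHCO3, CH2Cl2, 0 °C to rt; quick silica filtration
Reagents that add atoms: none
Why: Dess–Martin oxidation of the benzylic secondary alcohol under bicarbonate-buffered, non-enolising conditions removes the C4 stereocentre and should leave the C3 (S) centre untouched.

**Step 4**
Reactants: 5 (S)-7,4'-dibenzyloxyisoflavanone
Product: 6 (S)-dihydrodaidzein [(S)-7-hydroxy-3-(4-hydroxyphenyl)chroman-4-one]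
Conditions: H2 (1 atm), 10% Pd/C, EtOAc/THF, rt
Reagents that add atoms: none
Why: Pd-catalysed hydrogenolysis of the two aryl benzyl ethers is neutral, so C3 should not enolise, and the C4 ketone, deactivated as a vinylogous ester by the para C7 oxygen, should survive.

**Step 5**
Reactants: 7 prenyl bromide (1-bromo-3-methylbut-2-ene)
Product: 8 dimethylallyl diphosphate (isolated as the tris-ammonium salt)
Conditions: (Bu4N)3HP2O7 (2 equiv), MeCN, rt; Dowex 50W-X8 (NH4+ form), aq. NH4HCO3; cellulose chromatography; lyophilisation
Reagents that add atoms: tris(tetrabutylammonium) hydrogen diphosphate, CCCC[N+](CCCC)(CCCC)CCCC.CCCC[N+](CCCC)(CCCC)CCCC.CCCC[N+](CCCC)(CCCC)CCCC.OP(=O)([O-])OP(=O)([O-])[O-]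
Why: SN2 displacement of the primary allylic bromide by the diphosphate trianion in acetonitrile (allylic diphosphate synthesis by pyrophosphate alkylation) should give the linear diphosphate, with the excess of salt suppressing double alkylation.

**Step 6**
Reactants: 6 (S)-dihydrodaidzein; 8 dimethylallyl diphosphate (two equivalents, one per stage, each in slight excess)
Product: 10 (S)-7,4'-dihydroxy-6,3'-diprenylisoflavanone, via (S)-6-prenyldihydrodaidzein 9 (not isolated)
Conditions: (i) 7-DMATS-type A-ring prenyltransferase, 8 (1.3 equiv), HEPES pH 7.2, CaCl2 (5 mM), 5% DMSO, 30 °C; (ii) NovQ, 8 (1.3 equiv), same pot, 30 °C; EtOAc extraction, silica chromatography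
Reagents that add atoms: none
Why: Each enzyme ionises 8 to a dimethylallyl cation–diphosphate ion pair in an aromatic-lined pocket, the phenol-activated ring carbon held next to C1 of the cation attacks it, and loss of the arenium proton completes an enzymatic Friedel–Crafts alkylation; the closest known reaction type is the C-dimethylallylation of flavanones and isoflavones by DMATS-type and ABBA-type aromatic prenyltransferases. The first enzyme should alkylate the A ring at C6 (ortho to the C7–OH, para to O1) to give 9, and NovQ, whose native substrate 4-hydroxyphenylpyruvate is prenylated ortho to the hydroxyl of a para-substituted phenol, should then alkylate the B ring at C3' (ortho to the C4'–OH). No ring is closed and no stereocentre is created; the C3 (S) centre is only carried through, and pH 7.2, 30 °C and a high enzyme loading keep the time available for enolisation short. The selectivities needed are C6 over C8, C- over O-alkylation, attachment through the primary prenyl carbon, and one prenyl group per ring; the two free phenols supply the ortho activation and the binding handles, the B ring has only one kind of ortho position (C3' and C5' are equivalent), and the choice between C6 and C8 is made by the active site. Running the enzymes in sequence in one pot lets the A-ring alkylation be followed to completion before the second portion of 8 and the B-ring enzyme are added.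

**Compound list**
1 | daidzein | O=c1c(-c2ccc(O)cc2)coc2cc(O)ccc12 | starting material
2 | 7-benzyloxy-3-(4-benzyloxyphenyl)-4H-chromen-4-one | O=c1c(-c2ccc(OCc3ccccc3)cc2)coc2cc(OCc3ccccc3)ccc12 | intermediate
3 | racemic 7-benzyloxy-3-(4-benzyloxyphenyl)chroman-4-one (not isolated) | O=C1c2ccc(OCc3ccccc3)cc2OCC1c1ccc(OCc2ccccc2)cc1 | intermediate
4 | (3S,4S)-7-benzyloxy-3-(4-benzyloxyphenyl)chroman-4-ol (cis) | C(c1ccccc1)Oc1ccc([C@H]2COc3cc(OCc4ccccc4)ccc3[C@H]2O)cc1 | intermediate
5 | (S)-7-benzyloxy-3-(4-benzyloxyphenyl)chroman-4-one | C(c1ccccc1)Oc1ccc([C@H]2COc3cc(OCc4ccccc4)ccc3C2=O)cc1 | intermediate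
6 | (S)-dihydrodaidzein | Oc1ccc([C@H]2COc3cc(O)ccc3C2=O)cc1 | intermediate
7 | prenyl bromide | CC(C)=CCBr | starting material
8 | dimethylallyl diphosphate (drawn as free acid) | CC(C)=CCOP(=O)(O)OP(=O)(O)O | intermediate
9 | (S)-7-hydroxy-3-(4-hydroxyphenyl)-6-prenylchroman-4-one (not isolated) | Oc1ccc([C@H]2COc3cc(O)c(CC=C(C)C)cc3C2=O)cc1 | intermediate
10 | (S)-7,4'-dihydroxy-6,3'-diprenylisoflavanone | CC(C)=CCc1cc([C@H]2COc3cc(O)c(CC=C(C)C)cc3C2=O)ccc1O | target

**Step count and risks**
Total steps: 6. Longest linear sequence: 5 (steps 1, 2, 3, 4, 6).

Steps most likely to fail: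

1. Step 6. The bent, readily enolised 5-deoxy isoflavanone may be turned over slowly or with poor site fidelity, so that attack at C8 or at the C7 oxygen competes with C6 and the C3 centre epimerises during a long aqueous incubation. The fallback sets out from 1 and comes back at 10, moving the prenylation ahead of the stereocentre so that the enzymes work on a flat, achiral isoflavone, where incubation time and regioisomer separation carry no stereochemical penalty. Daidzein 1 would be treated with 8 and the same two enzymes to give 6,3'-diprenyldaidzein F1. Silylation (TBSCl, imidazole, DMF) would give the bis-TBS ether F2. Transfer hydrogenation with RuCl[(S,S)-TsDPEN](p-cymene) and HCO2H/Et3N, to which the trisubstituted prenyl alkenes are inert, would pass through the racemic silylated isoflavanone F3 to the (3S,4S)-cis-isoflavan-4-ol F4. Dess–Martin oxidation would give the (S)-isoflavanone F5, and pyridine-buffered HF·pyridine in THF at 0 °C would release the target 10.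

2. Step 2. The conjugate reduction may stall on the poorly soluble isoflavone, or the enol equilibration of 3 may be too slow relative to ketone reduction, giving incomplete conversion or lower cis and enantiomer selectivity. The fallback sets out from 1 and comes back at 6, replacing asymmetric catalysis by resolution. Catalytic transfer hydrogenation of daidzein 1 (Pd/C, HCO2NH4, MeOH, reflux) would give racemic dihydrodaidzein F6. Preparative chiral SFC on a polysaccharide phase would deliver (S)-6, and the (R)-fraction would be re-equilibrated with a trace of Et3N in MeOH and recycled.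

3. Step 4. Prolonged contact with Pd/H2 may over-reduce the benzylic C4 carbonyl or erode the C3 configuration on the catalyst surface. The fallback sets out from 5 and comes back at 6 by non-reductive Lewis-acid debenzylation: BCl3 with pentamethylbenzene as benzyl-cation scavenger in CH2Cl2 at −78 °C would give 6 directly, with no new intermediate.

**Further compounds**
F1 | step 6 | 6,3'-diprenyldaidzein | CC(C)=CCc1cc(-c2coc3cc(O)c(CC=C(C)C)cc3c2=O)ccc1O
F2 | step 6 | 7,4'-bis(tert-butyldimethylsilyloxy)-6,3'-diprenylisoflavone | CC(C)=CCc1cc(-c2coc3cc(O[Si](C)(C)C(C)(C)C)c(CC=C(C)C)cc3c2=O)ccc1O[Si](C)(C)C(C)(C)C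
F3 | step 6 | racemic 7,4'-bis(tert-butyldimethylsilyloxy)-6,3'-diprenylisoflavanone (not isolated) | CC(C)=CCc1cc(C2COc3cc(O[Si](C)(C)C(C)(C)C)c(CC=C(C)C)cc3C2=O)ccc1O[Si](C)(C)C(C)(C)C
F4 | step 6 | (3S,4S)-7,4'-bis(tert-butyldimethylsilyloxy)-6,3'-diprenylisoflavan-4-ol | CC(C)=CCc1cc([C@H]2COc3cc(O[Si](C)(C)C(C)(C)C)c(CC=C(C)C)cc3[C@H]2O)ccc1O[Si](C)(C)C(C)(C)C
F5 | step 6 | (S)-7,4'-bis(tert-butyldimethylsilyloxy)-6,3'-diprenylisoflavanone | CC(C)=CCc1cc([C@H]2COc3cc(O[Si](C)(C)C(C)(C)C)c(CC=C(C)C)cc3C2=O)ccc1O[Si](C)(C)C(C)(C)C
F6 | step 2 | racemic dihydrodaidzein | O=C1c2ccc(O)cc2OCC1c1ccc(O)cc1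
F0 | step 4 | none | none
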